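**Retrosynthetic overview**
1. The last step closes ring A (O1–C2). It then moves the allyl group from C7a to C3a by a cationic 1,2-shift inside an ipso-allyl arenium ion, and finally unmasks the C6 ketone.
2. The precursor of this cascade is a cyclohexadiene-1,2-diol, made by adding an (E)-configured 1-arylpropen-2-yl lithium reagent to an allyl o-quinol.
3. The o-quinol comes from enantioselective allylboration of symmetric 4,5-dimethoxy-o-benzoquinone, which is made from catechol. Its single carbinol centre is relayed to C2, C3 and C3a.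
4. The alkenyl iodide comes from 3,4,5-trimethoxybenzaldehyde (made from p-cresol) by boron-Wittig olefination and iodination.
5. Ring order: ring B (from catechol) and the aryl ring (from p-cresol) are present from the start, and ring A forms last.

Convention: ring atoms carry the benzofuran numbers of the target (O1, C2, C3, C3a, C4 to C7, C7a) in all intermediates.

**Step 1**
Reactants: 1 catechol
Product: 2 4,5-dimethoxy-1,2-benzoquinone
Conditions: PbO2 (3.3 equiv), NaOMe (0.2 equiv), MeOH, 0 °C to rt
Reagents that add atoms: methanol CO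
Why: Known oxidative methoxylation, in which oxidation to the o-quinone and conjugate (Michael) addition of methoxide alternate until the doubly vinylogous ester 2 is reached, which adds no more methanol; no stereocentre is formed.

**Step 2**
Reactants: 2 4,5-dimethoxy-1,2-benzoquinone
Product: 3 (6R)-6-hydroxy-3,4-dimethoxy-6-(prop-2-en-1-yl)cyclohexa-2,4-dien-1-one
Conditions: allylB(pin) (1.3 equiv), the appropriate enantiomer of 2-tert-butyl-6-({[1-(dimethylamino)-3-methyl-1-oxobutan-2-yl]amino}methyl)phenol (5 mol %), NaOt-Bu (5 mol %), MeOH (2 equiv), toluene, 0 °C; product kept cold and used promptly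
Reagents that add atoms: allylboronic acid pinacol ester C=CCB1OC(C)(C)C(C)(C)O1
Why: Proposed new method: the aminophenol exchanges with allylB(pin) to give a chiral allylboron species whose ammonium proton binds the neighbouring carbonyl of the 1,2-dione, so allyl is delivered through a closed six-membered chair transition state to one enantiotopic face of either homotopic carbonyl and sets the (R) carbinol centre, and only one addition occurs because the remaining carbonyl is a plain vinylogous ester; the closest known reaction type is the catalytic enantioselective allylboration of isatins and other activated ketones, not yet shown for o-quinones, and a test run decides which catalyst antipode gives (R).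

**Step 3**
Reactants: 4 p-cresol
Product: 7 3,5-dibromo-4-hydroxybenzaldehyde, via 2,6-dibromo-4-methylphenol 5 (not isolated), via 2,6-dibromo-4-(dibromomethyl)phenol 6 (not isolated)
Conditions: Br2 (4.1 equiv), 1,2-dichlorobenzene, 35 °C then 150 °C; H2O, 100 °C
Reagents that add atoms: bromine BrBr; water O
Why: Electrophilic aromatic bromination ortho to the hydroxyl, free-radical benzylic dibromination at high temperature and hydrolysis of the benzal bromide form the established technical route to this aldehyde; no stereocentre is formed.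

**Step 4**
Reactants: 7 3,5-dibromo-4-hydroxybenzaldehyde
Product: 9 3,4,5-trimethoxybenzaldehyde, via syringaldehyde 8 (not isolated)
Conditions: NaOMe (3.3 equiv), CuCl (10 mol %), DMF–MeOH, 115 °C; then Me2SO4 (1.2 equiv), 50 °C
Reagents that add atoms: sodium methoxide C[O-].[Na+]; dimethyl sulfate COS(=O)(=O)OC
Why: Copper-catalysed Ullmann-type methoxylation of both aryl bromides is followed by Williamson O-methylation of the sodium phenolate in the same pot, and the aldehyde survives both.

**Step 5**
Reactants: 9 3,4,5-trimethoxybenzaldehyde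
Product: 11 5-[(1E)-2-iodoprop-1-en-1-yl]-1,2,3-trimethoxybenzene, via alkenyl boronate 10 (not isolated)
Conditions: CH3CH(Bpin)2, lithium 2,2,6,6-tetramethylpiperidide, THF, 0 °C, then 9, −78 °C to rt; then NaOH, I2, THF–H2O, 0 °C
Reagents that add atoms: 1,1-bis(pinacolboryl)ethane CC(B1OC(C)(C)C(C)(C)O1)B1OC(C)(C)C(C)(C)O1; iodine [I][I]
Why: In the boron-Wittig olefination the syn boron–oxygen elimination places the aryl group trans to the remaining bulky Bpin, and base-mediated iododeboronation proceeds with retention, so aryl and iodine end up trans.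

**Step 6**
Reactants: 3 (6R)-6-hydroxy-3,4-dimethoxy-6-(prop-2-en-1-yl)cyclohexa-2,4-dien-1-one; 11 5-[(1E)-2-iodoprop-1-en-1-yl]-1,2,3-trimethoxybenzene
Product: 13 (1R,2S)-4,5-dimethoxy-1-(prop-2-en-1-yl)-2-[(1E)-1-(3,4,5-trimethoxyphenyl)prop-1-en-2-yl]cyclohexa-3,5-diene-1,2-diol, via alkenyllithium 12 (not isolated)
Conditions: 11, t-BuLi (2 equiv), Et2O, −78 °C; added to 3 pre-treated with LiN(SiMe3)2 (1 equiv), THF, −78 °C; H2O quench at −78 °C; crude diol kept cold and away from acid
Reagents that add atoms: none
Why: Lithium–iodine exchange with retention is followed by 1,2-addition of the hard alkenyllithium to the vinylogous-ester carbonyl (the first half of a Stork–Danheiser sequence) with the carbinol of 3 masked as its lithium alkoxide; attack anti to allyl should give mainly the trans diol, but this new carbinol centre is erased in step 7, so only the untouched (R) centre matters.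

**Step 7**
Reactants: 13 (1R,2S)-4,5-dimethoxy-1-(prop-2-en-1-yl)-2-[(1E)-1-(3,4,5-trimethoxyphenyl)prop-1-en-2-yl]cyclohexa-3,5-diene-1,2-diol
Product: 16 (2R,3S,3aS)-5-methoxy-3-methyl-3a-(prop-2-en-1-yl)-2-(3,4,5-trimethoxyphenyl)-3,3a-dihydro-1-benzofuran-6(2H)-one, via 7a-allyl-2,7a-dihydrobenzofuran 14 (not isolated), via 6,6-dimethyl ketal 15 (not isolated)
Conditions: camphorsulfonic acid (10 mol %), HC(OMe)3 (1.5 equiv), CH2Cl2, −40 to 0 °C; then 5% aq citric acid–THF, 0 °C
Reagents that add atoms: water O
Why: Proposed new method: acid ionises the styryl- and methoxy-stabilised carbinol at C3a (erasing that centre), the C7a hydroxyl closes suprafacially on the E-configured benzylic terminus so that least-motion rotation puts the aryl group anti to allyl (sets C2) and gives 14, protonation of its dienol ether at C3 gives an ipso-allyl arenium ion, and the allyl group then makes a suprafacial cationic 1,2-shift of pinacol or Wagner–Meerwein type, pushed by O1, to C3a, which carries more charge than C7 because it is alkyl-substituted while C7 sits next to the inductively withdrawing C6–OMe carbon; the shift is faster for the C3 epimer that has hydrogen and not methyl on the allyl face (sets C3 with methyl cis to aryl, and C3a), methanol traps the resulting dialkoxyallyl cation as 15, and mild hydrolysis frees the C6 ketone, the closest known reaction types being the pinacol rearrangement, the dienone–phenol rearrangement and Stork–Danheiser ionisation.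

**Compound list**
1 | catechol (benzene-1,2-diol) | Oc1ccccc1O | starting material
2 | 4,5-dimethoxy-1,2-benzoquinone (4,5-dimethoxycyclohexa-3,5-diene-1,2-dione) | COC1=CC(=O)C(=O)C=C1OC | intermediate
3 | (6R)-6-hydroxy-3,4-dimethoxy-6-(prop-2-en-1-yl)cyclohexa-2,4-dien-1-one | C=CC[C@@]1(O)C=C(OC)C(OC)=CC1=O | intermediate
4 | p-cresol (4-methylphenol) | Cc1ccc(O)cc1 | starting material
5 | 2,6-dibromo-4-methylphenol | Cc1cc(Br)c(O)c(Br)c1 | intermediate
6 | 2,6-dibromo-4-(dibromomethyl)phenol | Oc1c(Br)cc(C(Br)Br)cc1Br | intermediate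
7 | 3,5-dibromo-4-hydroxybenzaldehyde | O=Cc1cc(Br)c(O)c(Br)c1 | intermediate
8 | syringaldehyde (4-hydroxy-3,5-dimethoxybenzaldehyde, present as its sodium phenolate) | COc1cc(C=O)cc(OC)c1O | intermediate
9 | 3,4,5-trimethoxybenzaldehyde | COc1cc(C=O)cc(OC)c1OC | intermediate
10 | 4,4,5,5-tetramethyl-2-[(1Z)-1-(3,4,5-trimethoxyphenyl)prop-1-en-2-yl]-1,3,2-dioxaborolane (aryl and boron trans) | C/C(B1OC(C)(C)C(C)(C)O1)=C\c1cc(OC)c(OC)c(OC)c1 | intermediate
11 | 5-[(1E)-2-iodoprop-1-en-1-yl]-1,2,3-trimethoxybenzene (aryl and iodine trans) | C/C(I)=C\c1cc(OC)c(OC)c(OC)c1 | intermediate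
12 | [(1Z)-1-(3,4,5-trimethoxyphenyl)prop-1-en-2-yl]lithium (aryl and lithium trans) | C/C([Li])=C\c1cc(OC)c(OC)c(OC)c1 | intermediate
13 | (1R,2S)-4,5-dimethoxy-1-(prop-2-en-1-yl)-2-[(1E)-1-(3,4,5-trimethoxyphenyl)prop-1-en-2-yl]cyclohexa-3,5-diene-1,2-diol (expected major epimer; the C2 epimer reacts alike) | C=CC[C@@]1(O)C=C(OC)C(OC)=C[C@]1(O)/C(C)=C/c1cc(OC)c(OC)c(OC)c1 | intermediate
14 | (2S,7aR)-5,6-dimethoxy-3-methyl-7a-(prop-2-en-1-yl)-2-(3,4,5-trimethoxyphenyl)-2,7a-dihydro-1-benzofuran | C=CC[C@@]12C=C(OC)C(OC)=CC1=C(C)[C@H](c1cc(OC)c(OC)c(OC)c1)O2 | intermediate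
15 | (2R,3S,3aS)-5,6,6-trimethoxy-3-methyl-3a-(prop-2-en-1-yl)-2-(3,4,5-trimethoxyphenyl)-2,3,3a,6-tetrahydro-1-benzofuran | C=CC[C@]12C=C(OC)C(OC)(OC)C=C1O[C@@H](c1cc(OC)c(OC)c(OC)c1)[C@H]2C | intermediate
16 | (2R,3S,3aS)-5-methoxy-3-methyl-3a-(prop-2-en-1-yl)-2-(3,4,5-trimethoxyphenyl)-3,3a-dihydro-1-benzofuran-6(2H)-one | C=CC[C@]12C=C(OC)C(=O)C=C1O[C@@H](c1cc(OC)c(OC)c(OC)c1)[C@H]2C | target

**Step count**
Total steps: 7. Longest linear sequence: 5 (steps 3, 4, 5, 6 and 7, starting from 4).

**Steps most likely to fail**

Step 7 (new cascade). Four things can go wrong.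
- The allyl group may migrate to the unsubstituted C7 and the ring then aromatises.
- C3 may be protonated from the wrong face.
- A pinacol shift may occur before ring A closes and leave a ring-open dienone that mild acid cannot cyclise.
- Compound 14 may aromatise by a thermal sigmatropic shift.

The fallback sets out from 3 and 9 and comes back at 16. It uses only known chemistry and gives up the stereocentre of 3. Zn dust in AcOH reduces 3 to 2-allyl-4,5-dimethoxyphenol F1. PhI(OAc)2 in MeOH oxidises this to the quinone monoketal 2-allyl-4,4,5-trimethoxycyclohexa-2,5-dien-1-one F2. A salt-free Wittig reaction of 9 with EtPPh3Br and KN(SiMe3)2 gives (Z)-isoelemicin F3. The known acid-promoted cycloaddition of quinone monoketals with propenylarenes (SnCl4, CH2Cl2, −78 °C, aqueous work-up) joins F2 and F3 to 16 as a racemate, that is together with its mirror image ent-16 F4. This is removed by preparative HPLC on a chiral phase after the diastereomers have been separated.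

Step 2 (new substrate class). The o-quinone may react slowly or with low selectivity. Compound 3 can racemise by a degenerate α-ketol shift, dimerise, or aromatise to the allyl aryl ether.

The fallback sets out from 2 and comes back at 3. Barbier allylation with allyl bromide and indium powder in DMF, which is known for o-quinones and other 1,2-diones, gives 3 as a racemate, that is together with ent-3 F5. The enantiomers are separated by preparative supercritical-fluid chromatography on a chiral phase.

Step 6. The α-alkoxide lowers the electrophilicity of the carbonyl, and the alkoxide of 3 may rearrange before it is attacked.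

The fallback sets out from 3 and comes back at 13. Me3SiOTf and 2,6-lutidine convert 3 into the silyl ether (6R)-3,4-dimethoxy-6-(prop-2-en-1-yl)-6-[(trimethylsilyl)oxy]cyclohexa-2,4-dien-1-one F6. Compound 12 is transmetalated with CeCl3 and added to F6 to give (1S,6R)-3,4-dimethoxy-6-(prop-2-en-1-yl)-1-[(1E)-1-(3,4,5-trimethoxyphenyl)prop-1-en-2-yl]-6-[(trimethylsilyl)oxy]cyclohexa-2,4-dien-1-ol F7. Bu4NF buffered with AcOH then removes silicon to give 13.

**Further compounds**
F1 | step 7 | 2-allyl-4,5-dimethoxyphenol | C=CCc1cc(OC)c(OC)cc1O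
F2 | step 7 | 2-allyl-4,4,5-trimethoxycyclohexa-2,5-dien-1-one | C=CCC1=CC(OC)(OC)C(OC)=CC1=O
F3 | step 7 | (Z)-isoelemicin, 1,2,3-trimethoxy-5-[(1Z)-prop-1-en-1-yl]benzene | C/C=C\c1cc(OC)c(OC)c(OC)c1
F4 | step 7 | ent-16, (2S,3R,3aR)-5-methoxy-3-methyl-3a-(prop-2-en-1-yl)-2-(3,4,5-trimethoxyphenyl)-3,3a-dihydro-1-benzofuran-6(2H)-one | C=CC[C@@]12C=C(OC)C(=O)C=C1O[C@H](c1cc(OC)c(OC)c(OC)c1)[C@@H]2C
F5 | step 2 | ent-3, (6S)-6-hydroxy-3,4-dimethoxy-6-(prop-2-en-1-yl)cyclohexa-2,4-dien-1-one | C=CC[C@]1(O)C=C(OC)C(OC)=CC1=O
F6 | step 6 | (6R)-3,4-dimethoxy-6-(prop-2-en-1-yl)-6-[(trimethylsilyl)oxy]cyclohexa-2,4-dien-1-one | C=CC[C@@]1(O[Si](C)(C)C)C=C(OC)C(OC)=CC1=O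
F7 | step 6 | (1S,6R)-3,4-dimethoxy-6-(prop-2-en-1-yl)-1-[(1E)-1-(3,4,5-trimethoxyphenyl)prop-1-en-2-yl]-6-[(trimethylsilyl)oxy]cyclohexa-2,4-dien-1-ol | C=CC[C@@]1(O[Si](C)(C)C)C=C(OC)C(OC)=C[C@]1(O)/C(C)=C/c1cc(OC)c(OC)c(OC)c1
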